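**Assumption:** the target has no stereocentre and no stereogenic double bond, so it is achiral and "single enantiomer" sets no stereochemical task.

**Retrosynthetic overview** (disconnections listed from the first bond made to the last)
1. The only ring, the 2-pyranone, is made first: 1 and 2 are joined through 3, 4 and 5 to pyranone 6 (C5–C6 by γ-acylation of a β-ketoester dianion, then O1–C2 lactone closure).
2. Key disconnection C3–OMe: 6 → ylide 7 → 8, a carbene O–H insertion into methanol at the only ring C–H.
3. O4–CH3: 8 → 9 by O-methylation.
4. C–S last, because a sulfide would not survive the oxidant and carbene of line 2: 9 → 10 by thiol–ene addition to the terminal alkene.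

**Route**

Step 1
Reactants: 1 methyl 3-oxopentanoate; 2 undec-10-enoic acid
Product: 6 6-(dec-9-en-1-yl)-4-hydroxy-5-methyl-2H-pyran-2-one, via acylimidazole 3 (not isolated), via dilithium dianion 4 (not isolated), via diketo ester 5 (not isolated)
Conditions: 2, CDI (1.1 equiv), THF, rt; added to 1 (3.3 equiv)/LiN(iPr)2 (6.6 equiv), THF, −78 → −40 °C; AcOH quench, aqueous wash, excess 1 removed in vacuo; DBU (1.5 equiv), toluene, 80 °C; dilute HCl work-up
Reagents that add atoms: none
Why: Weiler-type Claisen acylation of the β-ketoester dianion at its γ-carbon by the N-acylimidazole (excess dianion absorbs the free imidazole and the acidic product), then DBU-promoted enol lactonisation of the 3,5-dioxo ester with loss of methanol; the stereocentre of 5 disappears on forming the pyranone.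

Step 2
Reactants: 6 6-(dec-9-en-1-yl)-4-hydroxy-5-methyl-2H-pyran-2-one
Product: 8 6-(dec-9-en-1-yl)-4-hydroxy-3-methoxy-5-methyl-2H-pyran-2-one, via phenyliodonium ylide 7 (not isolated)
Conditions: PhI(OAc)2 (1.1 equiv), K2CO3 (2.2 equiv), MeOH, 0 °C → rt; then Rh2(OAc)4 (1 mol%), 40 °C; dilute HCl work-up
Reagents that add atoms: methanol, CO
Why: Proposed new method: one-flask C3–H methoxylation, in which the acidic 4-hydroxy-2-pyranone (a cyclic 1,3-dicarbonyl enol) condenses with PhI(OAc)2 to the phenyliodonium ylide 7, Rh2(OAc)4 converts 7 into a dirhodium carbene with loss of PhI, and solvent methanol traps the carbene (oxonium ylide, proton shift, enolisation) to form the C3–O bond; the closest known reaction type is dirhodium-catalysed carbene O–H insertion of cyclic 2-diazo-1,3-dicarbonyl compounds and of malonate-derived iodonium ylides into alcohols, not yet shown as a C–H alkoxylation of 4-hydroxy-2-pyranones.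

Step 3
Reactants: 8 6-(dec-9-en-1-yl)-4-hydroxy-3-methoxy-5-methyl-2H-pyran-2-one
Product: 9 6-(dec-9-en-1-yl)-3,4-dimethoxy-5-methyl-2H-pyran-2-one
Conditions: Me2SO4 (1.5 equiv), K2CO3 (2 equiv), acetone, reflux
Reagents that add atoms: dimethyl sulfate, COS(=O)(=O)OC
Why: Williamson-type O-alkylation of the potassium pyranolate, under conditions known to favour the 4-methoxy-2-pyranone over the isomeric 2-methoxy-4-pyranone.

Step 4
Reactants: 9 6-(dec-9-en-1-yl)-3,4-dimethoxy-5-methyl-2H-pyran-2-one
Product: 10 3,4-dimethoxy-5-methyl-6-[10-(methylsulfanyl)decyl]-2H-pyran-2-one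
Conditions: MeSH (8 equiv), AIBN (10 mol%), degassed toluene, sealed tube, 70 °C
Reagents that add atoms: methanethiol, CS
Why: Radical thiol–ene reaction (anti-Markovnikov hydrothiolation): the methylthiyl radical adds to the terminal alkene carbon and the secondary radical takes H from MeSH to carry the chain, while the fully substituted ring double bonds add thiyl radicals only reversibly; it is an addition with no co-product.

**Compound list**
1 | methyl 3-oxopentanoate | CCC(=O)CC(=O)OC | starting material
2 | undec-10-enoic acid | C=CCCCCCCCCC(=O)O | starting material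
3 | 1-(undec-10-enoyl)-1H-imidazole (acylimidazole) | C=CCCCCCCCCC(=O)n1ccnc1 | intermediate (not isolated)
4 | dilithium dianion of methyl 3-oxopentanoate | CC=C([O-])C=C([O-])OC.[Li+].[Li+] | intermediate (not isolated)
5 | methyl 4-methyl-3,5-dioxopentadec-14-enoate (diketo ester, racemic) | COC(=O)CC(=O)C(C)C(=O)CCCCCCCCC=C | intermediate (not isolated)
6 | 6-(dec-9-en-1-yl)-4-hydroxy-5-methyl-2H-pyran-2-one | C=CCCCCCCCCc1oc(=O)cc(O)c1C | intermediate
7 | 6-(dec-9-en-1-yl)-5-methyl-2-oxo-3-(phenyliodonio)-2H-pyran-4-olate (phenyliodonium ylide) | C=CCCCCCCCCC1=C(C)C([O-])=C([I+]c2ccccc2)C(=O)O1 | intermediate (not isolated)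
8 | 6-(dec-9-en-1-yl)-4-hydroxy-3-methoxy-5-methyl-2H-pyran-2-one | C=CCCCCCCCCc1oc(=O)c(OC)c(O)c1C | intermediate
9 | 6-(dec-9-en-1-yl)-3,4-dimethoxy-5-methyl-2H-pyran-2-one | C=CCCCCCCCCc1oc(=O)c(OC)c(OC)c1C | intermediate
10 | 3,4-dimethoxy-5-methyl-6-[10-(methylsulfanyl)decyl]-2H-pyran-2-one | COc1c(C)c(CCCCCCCCCCSC)oc(=O)c1OC | target

**Total step count:** 4. **Longest linear sequence:** 4.

**Steps most likely to fail, with fallbacks**

Step 2 (the proposed new step). The ylide 7 may divert by iodine-to-oxygen phenyl migration or by Wolff-type ring contraction, or the carbene may insert into acetate in place of methanol. The fallback uses only known chemistry and brings the C3 methoxy group in before the ring is made. It sets out from 1 and uses 3. Regitz diazo transfer to 1 (p-acetamidobenzenesulfonyl azide, Et3N, MeCN) gives methyl 2-diazo-3-oxopentanoate F1. Rh2(OAc)4-catalysed O–H insertion of F1 into methanol gives methyl 2-methoxy-3-oxopentanoate F2. Double deprotonation with LiN(iPr)2 in THF gives the dilithium dianion of methyl 2-methoxy-3-oxopentanoate F3. Acylation of F3 at its γ-carbon with 3 gives methyl 2-methoxy-4-methyl-3,5-dioxopentadec-14-enoate F4. DBU in warm toluene lactonises F4, and the sequence comes back to the route at 8.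

Step 3. The 4-hydroxyl is flanked by the 3-methoxy and 5-methyl groups, and the pyranolate is ambident, so some 2-O-methylation to the 4-pyranone isomer is expected. The fallback sets out from 8 and comes back at 9 by a Mitsunobu etherification (MeOH, PPh3, diisopropyl azodicarboxylate, THF, 0 °C → rt). Here the pyranone acts as the acidic partner toward a methoxyphosphonium ion, a mode reported to alkylate 4-hydroxy-2-pyranones at O4. No new compound is made (F0).

Step 1. The acylation may be low-yielding, because free imidazole and the acidic product consume dianion and the acylimidazole can be enolised. The fallback sets out from 1 (as its dianion 4) and comes back at 5. Aldol addition of 4 to commercial undec-10-enal (THF, −78 °C) gives methyl 5-hydroxy-4-methyl-3-oxopentadec-14-enoate F5 as a diastereomer mixture. Dess–Martin oxidation of F5 gives 5, which is cyclised with DBU to 6 as in the route.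

**Further compounds**
F1 | step 2 | methyl 2-diazo-3-oxopentanoate | CCC(=O)C(=[N+]=[N-])C(=O)OC
F2 | step 2 | methyl 2-methoxy-3-oxopentanoate (racemic) | CCC(=O)C(OC)C(=O)OC
F3 | step 2 | dilithium dianion of methyl 2-methoxy-3-oxopentanoate | CC=C([O-])C(OC)=C([O-])OC.[Li+].[Li+]
F4 | step 2 | methyl 2-methoxy-4-methyl-3,5-dioxopentadec-14-enoate (stereoisomer mixture) | COC(=O)C(OC)C(=O)C(C)C(=O)CCCCCCCCC=C
F0 | step 3 | none | none
F5 | step 1 | methyl 5-hydroxy-4-methyl-3-oxopentadec-14-enoate (diastereomer mixture) | COC(=O)CC(=O)C(C)C(O)CCCCCCCCC=C
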